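(The data come from a simulation for substances that don't exist.)

Amber's free monomer goes into chains with a rate constant of 0.103 /h over its first 12.0 h, and red's with 0.0851 /h over its first 12.0 h. So amber is faster than red, although its loading of 1.3 mol% is below red's 1.6 mol%.

| flask | free monomer | initiator | temperature | remark | time |
|---|---|---|---|---|---|
| grey | 25 mM | 1.3 mol% | −20 °C | run made earlier |  |
| amber | 39 mM | 1.3 mol% | 25 °C | run made earlier |  |
| green | 78 mM | 1.3 mol% | −20 °C | run made earlier |  |
| red | 21 mM | 1.6 mol% | 25 °C | run made earlier |  |
| alder | 21 mM | 0.4 mol% | −15 °C |  | 50 h |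
| ash | 21 mM | 0.3 mol% | 55 °C |  | 50 h |
| elm | 80 mM | 5 mol% | 65 °C |  | 50 h |
| oak | 21 mM | 1.3 mol% | −5 °C |  | 50 h |
| maple | 21 mM | 1.3 mol% | 25 °C |  | 50 h |
| cedar | 21 mM | 0.3 mol% | 25 °C |  | 50 h |

| run | time / h | monomer in chains / % |
|---|---|---|
| grey | 60.0 | 2.6 |
| grey | 120 | 2.5 |
| grey | 192 | 5.2 |
| grey | 240 | 4.2 |
| amber | 6.00 | 51.1 |
| amber | 12.0 | 71.0 |
| amber | 20.0 | 84.4 |
| amber | 25.0 | 92.2 |
| green | 20.0 | 1.3 |
| green | 50.0 | 1.2 |
| green | 96.0 | 2.9 |
| green | 240 | 9.6 |
| red | 6.00 | 42.3 |
| red | 12.0 | 64.0 |
| red | 20.0 | 81.5 |
| red | 25.0 | 86.6 |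

(standard deviation of a reading: 1 percentage point)

- the analysis behind the earlier runs scatters by 1 percentage point, standard deviation

1. ranking by amount of monomer in chains, in percent of the free monomer charged, from high to low, at 50 h (alder / ash / elm / oak / maple / cedar)
2. the same order at 10 h (alder / ash / elm / oak / maple / cedar)
3. the amount of monomer in chains, in percent of the free monomer charged of the flask you put first, at 50 h
4. the amount of monomer in chains, in percent of the free monomer charged of the flask you put last, at 50 h

Treat the inverse of that pseudo-first-order rate constant as the time constant of the free monomer. The amber to red ratio is 1.21, and the root of the ratio of absolute initiator charged is 1.23, so I let the rate constant follow that root. Green gives 4.21 × 10⁻⁴ /h over 240 h. Put on green's charge, amber is 347 times faster, and that factor is temperature's. You can carry it as one slope, the overall activation energy 81.6 kJ/mol, which moves a rate constant from one temperature to another.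

Slowing is the other factor. Red's later rate constant, from 12.0 h to 25.0 h, reads 0.0760 /h, which I take as fading initiator. This rough reading gives a fade time of 110 h, and over 50 h at 25 °C that trims the straight count by a factor 0.804.

My reckoning starts from red. Cedar reaches 77.3%, and alder starts at 2.60 × 10⁻⁴ /h, which gives 1.29%. Ash starts at 0.747 /h and elm at 14.4 /h, faster than ash. Amber and red ran at 25 °C, below ash's 55 °C, so I read no fade for ash or elm, and I leave ash against cedar open.

The forecast commits: elm > maple > ash > cedar > oak > alder at 50 h, elm > ash > maple > cedar > oak > alder at 10 h, top 98%, low 1.2%, on the ground “Ash is fast, then stalls”. Its low is below mine.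

The flasks give elm > maple > cedar > ash > oak > alder and elm > ash > maple > cedar > oak > alder, with top 100% and low 1.10%. They part from the forecast at ash, which reads 65.4% at 10 h and 65.4% at 50 h, while cedar climbs from 31.9% to 72.2%.

    initiator → 2 initiating radical (k = 0.0460 /h, Ea = 102 kJ/mol)
    free monomer + initiating radical → growing radical + monomer in chains (k = 5.56 × 10⁶ /M/h, Ea = 44.0 kJ/mol)
    free monomer + growing radical → monomer in chains + growing radical, rate k3*[growing radical]*[free monomer] (k = 1.58 × 10⁶ /M/h, Ea = 46.0 kJ/mol)
    2 growing radical → dead chain (k = 1.10 × 10⁶ /M/s, Ea = 21.0 kJ/mol)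
    (constants at 25 °C)

Now carry 81.6 kJ/mol to the neighbour, alder's charge held at 10 °C instead of −15 °C. Start from alder's 2.60 × 10⁻⁴ /h. The slope gives a temperature factor of 28.7. So the neighbour's rate constant is 0.00745 /h, and over 50 h that puts 31.1% of the free monomer in chains. The same reckoning gave alder 1.29%, where the flask stands at 1.10%. The neighbour stands at 30.7%, with 77% of its initiator left.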